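## Structural features

The target is a bicyclic labdane diterpenoid (labdane numbering throughout): a trans-fused decalin made of ring A (C1–C5, C10) and ring B (C5–C10), with an exocyclic methylene C17 on C8 and the side chain CH2CH2C(CH3)=CHCO2H (C11–C16, E at C13=C14) on C9. Four stereocentres stand in a row along C4–C5–C10–C9. C4 (β-methyl C19, α-CH2OAc C18) and C10 (β-methyl C20) are quaternary and 1,3-related across C5, which carries 5α-H, and C9 carries 9α-H with the chain β. Fragile are the primary acetate beside a free carboxylic acid, the 8(17)-methylene, which slips into the ring under acid, the allylic C9–H, and the E geometry of the trisubstituted enoate. The acetate therefore has to go on late, and the acid has to be set free last without base, acid or hydride. The real difficulty lies in the two quaternary centres: their relative configuration and the distinction of the two one-carbon groups on C4. The key step exploits the fact that C18 on C4 and the C10–C9 bond are cis-1,3 across ring A, so that an ester from the C18 oxygen to the future C11 carboxyl can hold a C9≡C8 dienophile under the α face of the ring A diene C10=C5–C6=C7; ring B then closes and C10 is set from C4 alone.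

## Logic of the disconnections

33 to 32. The O–allyl bond of the C15 ester is the last bond to be broken in the forward sense. An allyl ester is a carboxyl mask that leaves without base, acid or hydride, so the C18 acetate survives, and the acid can travel masked through all earlier steps. The forward step must be a neutral palladium-catalysed allyl transfer.

32 to 30 and 31, then 30 to 29. The acetyl–O bond at C18 is cut, and behind it an O–Si bond. An acetate would not pass the enolate, hydride and fluoride steps, so the C18 oxygen is carried as a silyl ether and exchanged near the end. The demand is that silyl ether and allyl ester can be addressed separately.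

29 to 27 and 28. C13=C14 is cut. This removes the acid terminus and the alkene geometry and leaves a methyl ketone. The forward olefination must favour the E isomer on a methyl ketone.

27 to 26, then 26 to 24 and 25. The C11=C12 alkene is put back and then cut. The chain shrinks to a formyl group on C9, a one-carbon handle. The forward steps must olefinate a hindered β,γ-unsaturated aldehyde without epimerising or conjugating it, and must then reduce only the enone alkene.

24 to 23 to 22. Only the oxidation level of C11 changes. The ester is the robust form in which C11 passes the earlier steps, and it is what the cycloaddition delivers.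

22 to 20. The C9–H bond is removed and the alkene is shifted from C8=C17 to C8=C9. This erases the C9 stereocentre and puts C11 in conjugation with a tetrasubstituted alkene, the pattern of an alkynoate cycloadduct. The forward step must take a proton from C17 and not from C7, and must return a proton to the α face of C9.

20 to 19 to 18. The O–Si bond and then the C5–H and C6–H bonds are removed. Restoring C5=C6 erases the C5 stereocentre and gives the 1,4-cyclohexadiene of a cycloadduct. The forward hydrogenation must add to the α face of C5 and spare C8=C9.

18 to 17. The C11–O bond to the C18 oxygen is closed again. This shows the tether that ties C4 to C9. The forward step must open a hindered, strained lactone without moving the skipped diene.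

17 to 16. C9–C10 and C7–C8 are cut; this is the key disconnection. Ring B, the lactone ring and the C10 stereocentre vanish, and a monocyclic ester with one stereocentre is left. 16 has no other functional group and no β-hydrogen on the alkyl side of the ester, so it can be heated. The forward step must control regiochemistry and deliver the dienophile to the α face.

16 to 14 and 15. The ester C11–O bond is cut, which separates the chiral neopentyl alcohol from an achiral four-carbon alkynoic acid. The forward esterification must not isomerise the alkyne.

14 to 13, then 13 to 11 and 12. C18 goes back to the ester level, and the C5–C6 bond is cut at an enol triflate. Coupling at the triflate is preferred to dehydration of a tertiary vinyl carbinol, which risks allylic transposition and lactonisation onto the ester. The demand is a cross-coupling at a hindered, tetrasubstituted enol triflate.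

11 to 9, then 9 to 7 and 4. The C5–O bond of the triflate is cut, then C10–C20. The methyl enters at the only enolisable position, and its configuration does not matter because C10 becomes sp2.

7 to 3 and 4, then 3 to 1 and 2. C4–C19 is cut, then the enamine C–N bond. The one stereocentre from which all others are relayed is set by methylation of a chiral enamine of the β-keto ester. The demand is high facial selectivity in forming a quaternary centre.

## Other disconnections considered

Alternative 1: The cut is C9–C11, C10–C1 and C4=C5, which annulates ring A onto the ring B enone (R)-4-(tert-butyldimethylsilyloxy)-2-methylcyclohex-2-en-1-one A2. In the forward key step an organocopper reagent made from the Grignard reagent [2-(2-methyl-1,3-dioxolan-2-yl)ethyl]magnesium bromide A3 would add to C9 of A2 anti to the C8 silyloxy group. The C10 enolate would be trapped by the silyl vinyl ketone 2-(trimethylsilyl)pent-1-en-3-one A4, and base would take off silicon and close ring A by aldol condensation to give the octalone A1. In its favour: every operation is an established reaction type, so in mechanistic security this plan is better than the chosen one. C9 arrives with C11–C13 attached, which saves the aldehyde homologation (better). The C8 oxygen can become the methylene by oxidation and Wittig reaction, which avoids a deconjugation (better). A3 and A4 are simple reagents. Against it here: trapping a hindered, fully substituted enolate with A4 to make the quaternary C10 is prone to proton transfer. C4 and C5 would be set late, by reductive alkylation of the enone in A1 with a one-carbon electrophile. The C3 carbonyl is superfluous and has to be removed. Enantiopure A2 needs its own synthesis, and its stereocentre is destroyed later. Comparison: step economy should be about equal. Structurally the chosen plan carries no oxygen that has to be deleted and relays everything from C4, but it rests on an untested cycloaddition, whereas the risk of alternative 1 is spread over several precedented steps.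

Alternative 2: The cut is C4–C19 and C5–C6 on the ring A enone 3-[(triisopropylsilyloxy)methyl]cyclohex-2-en-1-one A6. In the forward key step a copper-catalysed enantioselective conjugate addition of a methylaluminium reagent under a chiral phosphoramidite ligand would make the C4 quaternary centre, and allylation of the resulting aluminium enolate trans to the silyloxymethyl group would give the ketone A5. In its favour: C4 would be set catalytically and together with C5, which is better than the stoichiometric auxiliary and the later hydrogenation of the chosen plan. The chemistry is precedented (better), and A6 is short to make. Against it here: ring B, the quaternary C10 and C9 remain unsolved. C10 is a carbonyl carbon in A5 and must be turned into a methyl-bearing quaternary centre of defined configuration, a new stereochemical problem of several steps. Aluminium enolates are also sluggish toward allyl halides. Comparison: better on C4 and on precedent, worse on C10 and C9, and probably longer overall, because nothing in A5 relays C4 to C10 the way the tether of the chosen plan does.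

Alternative 3: The cut is C5–C10 and C8–C9 in the acyclic trienal (2E)-6-{5-[(1E,3E)-4-(tert-butyldimethylsilyloxy)buta-1,3-dien-1-yl]-2,2-dimethyl-1,3-dioxan-5-yl}-3-methylhex-2-enal A8. In the forward key step a chiral cationic oxazaborolidine Lewis acid would activate the enal of A8 for an intramolecular Diels–Alder reaction that closes ring B and, through the four-carbon tether, ring A, giving the trans-fused adduct A7. In its favour: one catalytic step would close both rings and set C5, C9 and C10, with C11 already an aldehyde and C8 oxygenated for later methylenation. In rings and stereocentres per step it is better than the chosen plan. Its main risk, a β,β-disubstituted enal that must form a quaternary centre, is about equal to the risk of the chosen key step. Against it here: C4 is a symmetric spiro-ketal carbon in A7, so its two CH2O arms must later be told apart and one reduced to methyl, a new selectivity problem. A8 needs defined (E)-enal and (E,E)-diene geometry. C6=C7 must be hydrogenated and C8 converted. Comparison: step economy should be similar or slightly worse. The chosen plan has C4 unambiguous from the first step, while alternative 3 is superior in how much of the skeleton one step builds.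

Key step: step 8

Assumption: the methylation of the L-valine enamine in toluene with HMPA is taken to give the (R)-keto ester 7; the sense of this alkylation switches with the donor additive and with the antipode of the auxiliary, so the (R) series is reachable either way.

## Steps

Step 1
Reactants: 1 ethyl 2-oxocyclohexanecarboxylate; 2 L-valine tert-butyl ester (free base)
Product: 3 tert-butyl N-[2-(ethoxycarbonyl)cyclohex-1-en-1-yl]-L-valinate
Conditions: BF3·OEt2 (cat.), benzene, reflux, Dean–Stark
Reagents that add atoms: L-valine tert-butyl ester, CC(C)[C@H](N)C(=O)OC(C)(C)C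
Why: Enamine condensation of a β-keto ester with a primary amine gives the hydrogen-bonded enamino ester; removal of water drives it.

Step 2
Reactants: 3; 4 iodomethane
Product: 7 ethyl (1R)-1-methyl-2-oxocyclohexane-1-carboxylate, via N-lithio enamine 5 (not isolated), via methylated imine 6 (not isolated)
Conditions: LiN(iPr)2 (LDA), toluene, HMPA, −78 °C; MeI, −78 → −50 °C; then 1 M HCl, 0 °C
Reagents that add atoms: iodomethane, CI; water, O
Why: Asymmetric alkylation of a chelated lithio enamine (chiral-auxiliary enamine alkylation); the valine isopropyl group and the lithium-bound ligand shield one face, so the C4 quaternary centre should form with high selectivity, and mild acid hydrolyses the imine and returns the auxiliary.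

Step 3
Reactants: 7; 4 iodomethane
Product: 9 ethyl (1R)-1,3-dimethyl-2-oxocyclohexane-1-carboxylate (C3 epimers), via lithium enolate 8 (not isolated)
Conditions: LDA, THF, −78 °C; MeI, −78 → 0 °C
Reagents that add atoms: iodomethane, CI
Why: Enolate alkylation at the only enolisable position (the future C10); the new centre need not be controlled because it becomes sp2 in the next step.

Step 4
Reactants: 9
Product: 11 ethyl (1R)-1,3-dimethyl-2-{[(trifluoromethyl)sulfonyl]oxy}cyclohex-2-ene-1-carboxylate, via potassium enolate 10 (not isolated)
Conditions: KN(SiMe3)2 (KHMDS), THF, −78 → 0 °C; PhNTf2, −78 °C → rt; aq. NH4Cl work-up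
Reagents that add atoms: N-phenylbis(trifluoromethanesulfonimide), O=S(=O)(N(c1ccccc1)S(=O)(=O)C(F)(F)F)C(F)(F)F
Why: O-Triflation of the only possible enolate gives the tetrasubstituted enol triflate, as for 2,2,6-trisubstituted cyclohexanones; the ester has no α-hydrogen and is inert.

Step 5
Reactants: 11; 12 tributyl(vinyl)stannane
Product: 13 ethyl (1R)-2-ethenyl-1,3-dimethylcyclohex-2-ene-1-carboxylate
Conditions: Pd2(dba)3 (cat.), AsPh3, LiCl, NMP, 70 °C
Reagents that add atoms: tributyl(vinyl)stannane, C=C[Sn](CCCC)(CCCC)CCCC
Why: Stille coupling of an enol triflate with a vinylstannane; the arsine ligand and polar solvent speed transmetalation at the hindered triflate, and the diene forms without any cationic intermediate.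

Step 6
Reactants: 13
Product: 14 [(1R)-2-ethenyl-1,3-dimethylcyclohex-2-en-1-yl]methanol
Conditions: LiAlH4, Et2O, 0 °C
Reagents that add atoms: none
Why: Hydride reduction of the ester to the neopentyl alcohol (C18); the unactivated diene is untouched.

Step 7
Reactants: 14; 15 but-2-ynoic acid
Product: 16 [(1R)-2-ethenyl-1,3-dimethylcyclohex-2-en-1-yl]methyl but-2-ynoate
Conditions: DCC, DMAP (cat.), CH2Cl2, 0 °C → rt
Reagents that add atoms: but-2-ynoic acid, CC#CC(=O)O
Why: Steglich esterification; low temperature and catalytic DMAP keep the alkynoate from isomerising to the allenoate.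

Step 8
Reactants: 16
Product: 17 bridged lactone: 11,18-lactone of 18-hydroxy-12,13,14,15,16-pentanorlabda-5,8-dien-11-oic acid (10β-methyl; lactone bridge on the α face)
Conditions: 1,2-dichlorobenzene (0.01 M), BHT (cat.), degassed, 180 °C, sealed tube
Reagents that add atoms: none
Why: Proposed new method: a thermal, concerted but asynchronous suprafacial [4+2] cycloaddition (type 2 intramolecular Diels–Alder reaction) in which the butynoate, held by the four-atom tether C4–C18–O–C11 from the internal diene carbon C5, can lie only under the α face of the s-cis diene C10=C5–C6=C7; the closest known reaction types are the intermolecular thermal Diels–Alder reactions of 2,6,6-trimethyl-1-vinylcyclohexene with acetylenic esters and ester-tethered type 2 intramolecular Diels–Alder reactions that give bridgehead alkenes. Ring B closes by the cycloaddition itself (bonds C7–C8 and C9–C10, a six-membered 1,4-cyclohexadiene), and the seven-membered lactone closes at the same time as the 1,3-bridged ring of the type 2 mode, because C9 is tied to C5 and can bond only to the adjacent terminus C10. The one new stereocentre, C10, is controlled by C4: C18 is α, so C9 is delivered to the α face of C10 and the C20 methyl is left β. The selectivities needed are regiochemistry and facial selectivity at C10; both are enforced by the tether, and the electronic preference (ester β-carbon C8 to the unsubstituted terminus C7) points the same way. The step should be slow because C10 is a fully substituted terminus with an inside methyl and the ester must adopt its lactone-like conformer; high dilution and a radical inhibitor suppress intermolecular paths, and the ester has no β-hydrogen for thermal elimination. The C8=C9 alkene stays conjugated to C11 and C5=C6 stays isolated, as the later steps require.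

Step 9
Reactants: 17
Product: 18 methyl 18-hydroxy-12,13,14,15,16-pentanorlabda-5,8-dien-11-oate
Conditions: NaOMe (cat.), MeOH, 0 °C → rt
Reagents that add atoms: methanol, CO
Why: Transesterification of a lactone that holds two bridgehead alkenes, so opening is driven by strain relief and by the solvent excess; low temperature and catalytic base should leave the doubly allylic C7–H untouched.

Step 10
Reactants: 18
Product: 19 methyl 18-hydroxy-12,13,14,15,16-pentanorlabd-8-en-11-oate (5α-H)
Conditions: H2 (1 atm), [Ir(cod)(PCy3)(py)]PF6 (Crabtree's catalyst, cat.), CH2Cl2, rt
Reagents that add atoms: none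
Why: Hydroxyl-directed homogeneous hydrogenation: the homoallylic C18 hydroxyl on the α face binds iridium and delivers hydrogen to the α face of C5=C6, which is also the face away from the two β-methyls, setting 5α-H; the tetrasubstituted, ester-conjugated C8=C9 should not react.

Step 11
Reactants: 19
Product: 20 methyl 18-(tert-butyldimethylsilyloxy)-12,13,14,15,16-pentanorlabd-8-en-11-oate
Conditions: TBSCl, imidazole, DMF, rt
Reagents that add atoms: tert-butyldimethylsilyl chloride, CC(C)(C)[Si](C)(C)Cl
Why: Standard silylation of a primary alcohol; the silyl ether tolerates the enolate, hydride, oxidation and olefination steps that follow.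

Step 12
Reactants: 20
Product: 22 methyl 18-(tert-butyldimethylsilyloxy)-12,13,14,15,16-pentanorlabd-8(17)-en-11-oate (9α-H), via lithium dienolate 21 (not isolated)
Conditions: LDA, THF, −78 → 0 °C; then AcOH, THF, −78 °C
Reagents that add atoms: none
Why: Deconjugative kinetic protonation of an ester dienolate: carbonyl-directed γ-deprotonation takes the C17 methyl, the γ-carbon cis to the ester (the kinetic preference known for β,β-disubstituted enoates), and the dienolate is protonated at the α-carbon C9. The proton arrives axially from the α face, anti to the axial C20 methyl, giving 9α-H with the ester equatorial.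

Step 13
Reactants: 22
Product: 23 18-(tert-butyldimethylsilyloxy)-12,13,14,15,16-pentanorlabd-8(17)-en-11-ol
Conditions: LiAlH4, Et2O, 0 °C → rt
Reagents that add atoms: none
Why: Hydride reduction of the ester to the primary alcohol; the medium is not basic enough to epimerise C9, and the silyl ether and alkene are inert.

Step 14
Reactants: 23
Product: 24 18-(tert-butyldimethylsilyloxy)-12,13,14,15,16-pentanorlabd-8(17)-en-11-al
Conditions: Dess–Martin periodinane, NaHCO3, CH2Cl2, 0 °C → rt
Reagents that add atoms: none
Why: Buffered Dess–Martin oxidation gives the β,γ-unsaturated aldehyde without acid or base strong enough to move the alkene; the 9β-formyl group is equatorial, the more stable epimer.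

Step 15
Reactants: 24; 25 1-(triphenylphosphoranylidene)propan-2-one
Product: 26 (11E)-18-(tert-butyldimethylsilyloxy)-14,15-dinorlabda-8(17),11-dien-13-one
Conditions: toluene, 90 °C
Reagents that add atoms: 1-(triphenylphosphoranylidene)propan-2-one, CC(=O)C=P(c1ccccc1)(c1ccccc1)c1ccccc1
Why: Wittig reaction of a stabilised ylide under neutral conditions gives the (E)-enone and should not epimerise or conjugate the aldehyde.

Step 16
Reactants: 26
Product: 27 18-(tert-butyldimethylsilyloxy)-14,15-dinorlabd-8(17)-en-13-one
Conditions: [(Ph3P)CuH]6 (Stryker's reagent), benzene, H2O (trace), rt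
Reagents that add atoms: none
Why: Copper hydride conjugate reduction is specific for the enone alkene; the isolated 1,1-disubstituted C8=C17 alkene and the silyl ether are not touched.

Step 17
Reactants: 27; 28 allyl diethylphosphonoacetate
Product: 29 allyl (13E)-18-(tert-butyldimethylsilyloxy)labda-8(17),13-dien-15-oate
Conditions: NaH, THF, 0 °C → 50 °C
Reagents that add atoms: allyl diethylphosphonoacetate, C=CCOC(=O)CP(=O)(OCC)OCC
Why: Horner–Wadsworth–Emmons olefination of a methyl ketone, as used for this type of labdane side chain; the E isomer (chain trans to the ester) should predominate and is purified by chromatography.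

Step 18
Reactants: 29
Product: 30 allyl (13E)-18-hydroxylabda-8(17),13-dien-15-oate
Conditions: Bu4NF (TBAF), THF, rt
Reagents that add atoms: none
Why: Fluoride cleavage of the silyl ether; the allyl enoate and the alkenes are stable to it.

Step 19
Reactants: 30; 31 acetic anhydride
Product: 32 allyl (13E)-18-acetoxylabda-8(17),13-dien-15-oate
Conditions: pyridine, DMAP (cat.), CH2Cl2, rt
Reagents that add atoms: acetic anhydride, CC(=O)OC(C)=O
Why: DMAP-catalysed acetylation of the neopentyl primary alcohol; nothing else in the molecule is acylated.

Step 20
Reactants: 32
Product: 33 (13E)-18-acetoxylabda-8(17),13-dien-15-oic acid (target)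
Conditions: Pd(PPh3)4 (cat.), morpholine, THF, rt; work-up at pH 4
Reagents that add atoms: none
Why: Tsuji–Trost deallylation: zerovalent palladium ionises the allyl ester and morpholine traps the allyl group, releasing the acid under neutral conditions that leave the acetate, the exocyclic alkene and the E-enoate untouched.

## Compound list

1 | ethyl 2-oxocyclohexanecarboxylate | CCOC(=O)C1CCCCC1=O | starting material
2 | L-valine tert-butyl ester | CC(C)[C@H](N)C(=O)OC(C)(C)C | starting material
3 | tert-butyl N-[2-(ethoxycarbonyl)cyclohex-1-en-1-yl]-L-valinate | CCOC(=O)C1=C(N[C@@H](C(C)C)C(=O)OC(C)(C)C)CCCC1 | intermediate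
4 | iodomethane | CI | starting material
5 | N-lithio derivative of 3 (lithium aza-enolate) | CCOC(=O)C1=C(N([Li])[C@@H](C(C)C)C(=O)OC(C)(C)C)CCCC1 | intermediate
6 | tert-butyl N-[(2R)-2-(ethoxycarbonyl)-2-methylcyclohexylidene]-L-valinate | CCOC(=O)[C@]1(C)CCCCC1=N[C@@H](C(C)C)C(=O)OC(C)(C)C | intermediate
7 | ethyl (1R)-1-methyl-2-oxocyclohexane-1-carboxylate | CCOC(=O)[C@]1(C)CCCCC1=O | intermediate
8 | lithium (6R)-6-(ethoxycarbonyl)-6-methylcyclohex-1-en-1-olate | CCOC(=O)[C@]1(C)CCCC=C1O[Li] | intermediate
9 | ethyl (1R)-1,3-dimethyl-2-oxocyclohexane-1-carboxylate (C3 epimers) | CCOC(=O)[C@]1(C)CCCC(C)C1=O | intermediate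
10 | potassium (6R)-6-(ethoxycarbonyl)-2,6-dimethylcyclohex-1-en-1-olate | CCOC(=O)[C@]1(C)CCCC(C)=C1O[K] | intermediate
11 | ethyl (1R)-1,3-dimethyl-2-{[(trifluoromethyl)sulfonyl]oxy}cyclohex-2-ene-1-carboxylate | CCOC(=O)[C@]1(C)CCCC(C)=C1OS(=O)(=O)C(F)(F)F | intermediate
12 | tributyl(vinyl)stannane | C=C[Sn](CCCC)(CCCC)CCCC | starting material
13 | ethyl (1R)-2-ethenyl-1,3-dimethylcyclohex-2-ene-1-carboxylate | CCOC(=O)[C@]1(C)CCCC(C)=C1C=C | intermediate
14 | [(1R)-2-ethenyl-1,3-dimethylcyclohex-2-en-1-yl]methanol | OC[C@]1(C)CCCC(C)=C1C=C | intermediate
15 | but-2-ynoic acid | CC#CC(=O)O | starting material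
16 | [(1R)-2-ethenyl-1,3-dimethylcyclohex-2-en-1-yl]methyl but-2-ynoate | CC#CC(=O)OC[C@]1(C)CCCC(C)=C1C=C | intermediate
17 | 11,18-lactone of 18-hydroxy-12,13,14,15,16-pentanorlabda-5,8-dien-11-oic acid (10β-methyl, α-face bridge) | CC1=C2C(=O)OC[C@]3(C)CCC[C@@]2(C)C3=CC1 | intermediate
18 | methyl 18-hydroxy-12,13,14,15,16-pentanorlabda-5,8-dien-11-oate | CC1=C(C(=O)OC)[C@@]2(C)CCC[C@@](C)(CO)C2=CC1 | intermediate
19 | methyl 18-hydroxy-12,13,14,15,16-pentanorlabd-8-en-11-oate (5α-H) | CC1=C(C(=O)OC)[C@@]2(C)CCC[C@@](C)(CO)[C@@H]2CC1 | intermediate
20 | methyl 18-(tert-butyldimethylsilyloxy)-12,13,14,15,16-pentanorlabd-8-en-11-oate | CC1=C(C(=O)OC)[C@@]2(C)CCC[C@@](C)(CO[Si](C)(C)C(C)(C)C)[C@@H]2CC1 | intermediate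
21 | lithium dienolate of 20 (C9=C11 enolate, C8=C17 methylene) | C=C1CC[C@H]2[C@](C)(CO[Si](C)(C)C(C)(C)C)CCC[C@]2(C)C1=C(OC)O[Li] | intermediate
22 | methyl 18-(tert-butyldimethylsilyloxy)-12,13,14,15,16-pentanorlabd-8(17)-en-11-oate (9α-H) | C=C1CC[C@H]2[C@](C)(CO[Si](C)(C)C(C)(C)C)CCC[C@]2(C)[C@H]1C(=O)OC | intermediate
23 | 18-(tert-butyldimethylsilyloxy)-12,13,14,15,16-pentanorlabd-8(17)-en-11-ol | C=C1CC[C@H]2[C@](C)(CO[Si](C)(C)C(C)(C)C)CCC[C@]2(C)[C@H]1CO | intermediate
24 | 18-(tert-butyldimethylsilyloxy)-12,13,14,15,16-pentanorlabd-8(17)-en-11-al | C=C1CC[C@H]2[C@](C)(CO[Si](C)(C)C(C)(C)C)CCC[C@]2(C)[C@H]1C=O | intermediate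
25 | 1-(triphenylphosphoranylidene)propan-2-one | CC(=O)C=P(c1ccccc1)(c1ccccc1)c1ccccc1 | starting material
26 | (11E)-18-(tert-butyldimethylsilyloxy)-14,15-dinorlabda-8(17),11-dien-13-one | C=C1CC[C@H]2[C@](C)(CO[Si](C)(C)C(C)(C)C)CCC[C@]2(C)[C@H]1/C=C/C(C)=O | intermediate
27 | 18-(tert-butyldimethylsilyloxy)-14,15-dinorlabd-8(17)-en-13-one | C=C1CC[C@H]2[C@](C)(CO[Si](C)(C)C(C)(C)C)CCC[C@]2(C)[C@H]1CCC(C)=O | intermediate
28 | allyl diethylphosphonoacetate | C=CCOC(=O)CP(=O)(OCC)OCC | starting material
29 | allyl (13E)-18-(tert-butyldimethylsilyloxy)labda-8(17),13-dien-15-oate | C=C1CC[C@H]2[C@](C)(CO[Si](C)(C)C(C)(C)C)CCC[C@]2(C)[C@H]1CC/C(C)=C/C(=O)OCC=C | intermediate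
30 | allyl (13E)-18-hydroxylabda-8(17),13-dien-15-oate | C=C1CC[C@H]2[C@](C)(CO)CCC[C@]2(C)[C@H]1CC/C(C)=C/C(=O)OCC=C | intermediate
31 | acetic anhydride | CC(=O)OC(C)=O | starting material
32 | allyl (13E)-18-acetoxylabda-8(17),13-dien-15-oate | C=C1CC[C@H]2[C@](C)(COC(C)=O)CCC[C@]2(C)[C@H]1CC/C(C)=C/C(=O)OCC=C | intermediate
33 | (13E)-18-acetoxylabda-8(17),13-dien-15-oic acid | C=C1CC[C@H]2[C@](C)(COC(C)=O)CCC[C@]2(C)[C@H]1CC/C(C)=C/C(=O)O | target

## Step count and least certain steps

Total: 20 steps. Longest linear sequence: 20 steps (1 to 33).

**Step 8 (key step, the one step beyond known chemistry).** The most likely failure is that the bridged transition state is not reached below the temperature at which other paths take over. The ester must turn into its lactone-like conformer, and C9 must bond to the fully substituted C10 beside the inside C20 methyl. Intermolecular cycloaddition or a 1,5-hydrogen shift in the diene could then compete.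

**Step 12.** The likely failures are loss of regiocontrol in the γ-deprotonation (C7 instead of C17, which leads to the endocyclic isomer) and reconjugation during the quench, because C9–H of the product is acidic.
Fallback, from 20 directly to 22: photochemical deconjugation (254 nm, hexane, catalytic 1,2-dimethylimidazole). This is an excited-state 1,5-hydrogen shift from C17, the only γ-carbon cis to the ester, followed by α-face ketonisation of the dienol. It uses no enolate and makes no new compound (F0).

**Step 9.** The likely failures are slow addition of methoxide to the hindered lactone carbonyl and base-induced migration of the skipped diene into conjugation with the ester through the doubly allylic C7–H.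
Fallback, from 17 back to 18: LiAlH4 opens the lactone to the diol 11,18-dihydroxy-12,13,14,15,16-pentanorlabda-5,8-diene F1. MnO2 then oxidises only the allylic C11 hydroxyl and gives 18-hydroxy-12,13,14,15,16-pentanorlabda-5,8-dien-11-al F2. Pinnick oxidation (NaClO2, NaH2PO4, 2-methylbut-2-ene) gives 18-hydroxy-12,13,14,15,16-pentanorlabda-5,8-dien-11-oic acid F3, and trimethylsilyldiazomethane in methanol gives 18.

**Step 10.** The likely failures are migration of C5=C6 toward C6=C7 at an iridium hydride and incomplete facial control if the hydroxyl does not bind.
Fallback, from 18 back to 20: 18 is silylated first (TBSCl, imidazole) to methyl 18-(tert-butyldimethylsilyloxy)-12,13,14,15,16-pentanorlabda-5,8-dien-11-oate F4. F4 is hydrogenated over Pd/C in ethyl acetate, where the two axial β-methyls at C4 and C10 steer hydrogen to the α face, as in the heterogeneous hydrogenation of related drima-5,8-diene esters. The product is 20.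

**Step 17.** The likely failure is incomplete E selectivity in the olefination of a methyl ketone, with loss of material as the Z isomer.
Fallback, from 27 back to 29 (carbometalation in place of olefination): the kinetic enolate of 27 (LDA, THF, −78 °C, deprotonation at the C16 methyl) is trapped with ClP(O)(OEt)2 to give diethyl 18-(tert-butyldimethylsilyloxy)-14,15-dinorlabda-8(17),13(16)-dien-13-yl phosphate F5. Elimination with excess LDA (−78 °C → rt) then gives the terminal alkyne 18-(tert-butyldimethylsilyloxy)-15,16-dinorlabd-8(17)-en-13-yne F6. Zirconium-catalysed syn-carboalumination of F6 (AlMe3, Cp2ZrCl2 cat., CH2Cl2), followed by n-BuLi and allyl chloroformate, places the new methyl and the ester cis on the alkene and should give 29 as the E isomer only.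

## Further compounds

F0 | step 12 | none | none
F1 | step 9 | 11,18-dihydroxy-12,13,14,15,16-pentanorlabda-5,8-diene | CC1=C(CO)[C@@]2(C)CCC[C@@](C)(CO)C2=CC1
F2 | step 9 | 18-hydroxy-12,13,14,15,16-pentanorlabda-5,8-dien-11-al | CC1=C(C=O)[C@@]2(C)CCC[C@@](C)(CO)C2=CC1
F3 | step 9 | 18-hydroxy-12,13,14,15,16-pentanorlabda-5,8-dien-11-oic acid | CC1=C(C(=O)O)[C@@]2(C)CCC[C@@](C)(CO)C2=CC1
F4 | step 10 | methyl 18-(tert-butyldimethylsilyloxy)-12,13,14,15,16-pentanorlabda-5,8-dien-11-oate | CC1=C(C(=O)OC)[C@@]2(C)CCC[C@@](C)(CO[Si](C)(C)C(C)(C)C)C2=CC1
F5 | step 17 | diethyl 18-(tert-butyldimethylsilyloxy)-14,15-dinorlabda-8(17),13(16)-dien-13-yl phosphate | C=C1CC[C@H]2[C@](C)(CO[Si](C)(C)C(C)(C)C)CCC[C@]2(C)[C@H]1CCC(=C)OP(=O)(OCC)OCC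
F6 | step 17 | 18-(tert-butyldimethylsilyloxy)-15,16-dinorlabd-8(17)-en-13-yne | C=C1CC[C@H]2[C@](C)(CO[Si](C)(C)C(C)(C)C)CCC[C@]2(C)[C@H]1CCC#C
A1 | alternative 1 | 8α-(tert-butyldimethylsilyloxy)-4,10β-dimethyl-9β-[2-(2-methyl-1,3-dioxolan-2-yl)ethyl]-Δ4-octal-3-one | [C@@H]1(O[Si](C)(C)C(C)(C)C)CCC2=C(C)C(=O)CC[C@]2(C)[C@H]1CCC1(C)OCCO1
A2 | alternative 1 | (R)-4-(tert-butyldimethylsilyloxy)-2-methylcyclohex-2-en-1-one | CC1=C[C@H](O[Si](C)(C)C(C)(C)C)CCC1=O
A3 | alternative 1 | [2-(2-methyl-1,3-dioxolan-2-yl)ethyl]magnesium bromide | CC1(CC[Mg]Br)OCCO1
A4 | alternative 1 | 2-(trimethylsilyl)pent-1-en-3-one | CCC(=O)C(=C)[Si](C)(C)C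
A5 | alternative 2 | 2-allyl-3-methyl-3-[(triisopropylsilyloxy)methyl]cyclohexanone (allyl trans to CH2OSi) | C=CC[C@H]1[C@](C)(CO[Si](C(C)C)(C(C)C)C(C)C)CCCC1=O
A6 | alternative 2 | 3-[(triisopropylsilyloxy)methyl]cyclohex-2-en-1-one | O=C1C=C(CO[Si](C(C)C)(C(C)C)C(C)C)CCC1
A7 | alternative 3 | trans-fused cycloadduct: 8β-(tert-butyldimethylsilyloxy)-10β-methyl-Δ6-octalin-9β-carbaldehyde with C4 spiro-fused to a 2,2-dimethyl-1,3-dioxane | [C@H]1(O[Si](C)(C)C(C)(C)C)C=C[C@H]2C3(COC(C)(C)OC3)CCC[C@]2(C)[C@H]1C=O
A8 | alternative 3 | (2E)-6-{5-[(1E,3E)-4-(tert-butyldimethylsilyloxy)buta-1,3-dien-1-yl]-2,2-dimethyl-1,3-dioxan-5-yl}-3-methylhex-2-enal | O=C/C=C(\C)CCCC1(COC(C)(C)OC1)/C=C/C=C/O[Si](C)(C)C(C)(C)C
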